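**Plan**

1. Retrosynthesis (pyran numbered O1, C2 = CHMe, C3 = CH–CH2OH, C4 = CH–CH2CO2R, C5 = C–CO2Me, C6 = CH=): cut first the CH2–C(aryl) bond of the arylethyl ester, giving the O-vinyl ester of the pyranylacetic acid and 3,4-bis(benzyloxy)iodobenzene. Then cut C6 and the O1–C6 enol-ether bond back to a δ-lactone whose α-carbon is C5, then the C4–CH2CO2Me bond (Michael), the lactone C=C (metathesis) and the C3–vinyl bond (epoxide opening).
2. Enabling feature: the ester oxygen sits on the carbon β to C1 of the catechol ring (O–CH2–CH2–Ar). This unit is the anti-Markovnikov hydroarylation product of an O–CH=CH2 group: an aryl σ-radical at C1 of the 3,4-dioxygenated benzene ring adds to the unsubstituted vinyl carbon, and the α-acyloxy radical is capped with a hydrogen atom.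
3. Forward order: epoxy alcohol → 2-vinyl-1,3-diol → acrylate → ring-closing metathesis to the cis-5,6-disubstituted dihydropyranone (first ring) → malonate addition and demethoxycarbonylation → α-formylation → acid methanolysis that turns the lactone into the 3,4-dihydro-2H-pyran-5-carboxylate.
4. Then selective saponification → vinyl ester → union with the aryl iodide (benzene ring attached last) → hydrogenolysis of the three benzyl ethers.
5. Stereochemistry: C2 from Katsuki–Sharpless epoxidation of (E)-crotyl alcohol; C3 from invertive vinyl-cuprate opening of that epoxide (2,3-cis); C4 from conjugate addition anti to the C3 substituent (3,4-trans). No stereocentre is touched afterwards.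

Key step: step 14

**Route**

Step 1
Reactants: 1 (2E)-but-2-en-1-ol
Product: 2 [(2S,3S)-3-methyloxiran-2-yl]methanol
Conditions: Ti(OiPr)4 (cat.), L-(+)-diisopropyl tartrate (cat.), t-BuOOH, 4 Å MS, CH2Cl2, −20 °C
Reagents that add atoms: tert-butyl hydroperoxide, CC(C)(C)OO
Why: Katsuki–Sharpless asymmetric epoxidation of an (E)-allylic alcohol, in which the L-(+)-tartrate/titanium catalyst should deliver oxygen to the face that gives the (2S,3S)-epoxide with high enantioselectivity, fixing the methyl-bearing C–O centre (later C2) and the centre that is inverted in step 2.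

Step 2
Reactants: 2 [(2S,3S)-3-methyloxiran-2-yl]methanol
Product: 3 (2R,3S)-2-ethenylbutane-1,3-diol
Conditions: CH2=CHMgBr (3 equiv), CuI (10 mol %), THF, −40 → −20 °C; aq. NH4Cl
Reagents that add atoms: vinylmagnesium bromide, C=C[Mg]Br
Why: Copper-catalysed Grignard (cuprate SN2) opening of a trans-2,3-epoxy alcohol, which for the magnesium alkoxide should take place at C2 with inversion to give the 1,3-diol, so that the vinyl-bearing centre (later C3) is set against the untouched carbinol centre in the sense that becomes 2,3-cis in the ring; a minor 1,2-diol regioisomer, if formed, is removable by periodate cleavage.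

Step 3
Reactants: 3 (2R,3S)-2-ethenylbutane-1,3-diol
Product: 4 (2S,3R)-3-[(benzyloxy)methyl]pent-4-en-2-ol
Conditions: NaH (1.0 equiv), BnBr (1.0 equiv), Bu4NI (cat.), THF, 0 °C → rt
Reagents that add atoms: benzyl bromide, BrCc1ccccc1
Why: Williamson etherification in which the less hindered, more acidic primary hydroxyl of the 1,3-diol should be alkylated in preference to the secondary one, with no stereocentre affected.

Step 4
Reactants: 4 (2S,3R)-3-[(benzyloxy)methyl]pent-4-en-2-ol
Product: 5 (2S,3R)-3-[(benzyloxy)methyl]pent-4-en-2-yl prop-2-enoate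
Conditions: CH2=CHCOCl, Et3N, DMAP (cat.), CH2Cl2, 0 °C
Reagents that add atoms: acryloyl chloride, C=CC(=O)Cl
Why: Standard acylation of a secondary alcohol with an acid chloride under amine/DMAP catalysis, with retention at the carbinol centre because the C–O bond is not broken.

Step 5
Reactants: 5 (2S,3R)-3-[(benzyloxy)methyl]pent-4-en-2-yl prop-2-enoate
Product: 6 (5R,6S)-5-[(benzyloxy)methyl]-6-methyl-5,6-dihydro-2H-pyran-2-one (5,6-cis)
Conditions: second-generation Grubbs catalyst RuCl2(=CHPh)(H2IMes)(PCy3) (5 mol %), CH2Cl2 (0.01 M), 40 °C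
Reagents that add atoms: none
Why: Ring-closing metathesis of an acrylate with a terminal vinyl group, a standard entry to α,β-unsaturated δ-lactones, should close the six-membered ring with loss of ethene while both stereocentres stay as spectators.

Step 6
Reactants: 6 (5R,6S)-5-[(benzyloxy)methyl]-6-methyl-5,6-dihydro-2H-pyran-2-one
Product: 7 dimethyl 2-[(2S,3R,4R)-3-[(benzyloxy)methyl]-2-methyl-6-oxooxan-4-yl]propanedioate
Conditions: CH2(CO2Me)2 (1.5 equiv), NaH (0.2 equiv), THF, 0 °C → rt
Reagents that add atoms: dimethyl malonate, COC(=O)CC(=O)OC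
Why: Michael addition of a malonate to an unsaturated δ-lactone, in which axial attack on the half-chair anti to the pseudo-axial CH2OBn group on the neighbouring carbon (and anti to the 1,3-related methyl group) should set the new centre (later C4) trans to the CH2OBn-bearing centre.

Step 7
Reactants: 7 dimethyl 2-[(2S,3R,4R)-3-[(benzyloxy)methyl]-2-methyl-6-oxooxan-4-yl]propanedioate
Product: 8 methyl 2-[(2S,3R,4R)-3-[(benzyloxy)methyl]-2-methyl-6-oxooxan-4-yl]acetate
Conditions: LiCl, H2O, DMSO, 140 °C
Reagents that add atoms: none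
Why: Krapcho dealkoxycarbonylation should remove one malonate ester by chloride attack on its methyl group and loss of CO2, leaving the lactone, the benzyl ether and the three stereocentres untouched.

Step 8
Reactants: 8 methyl 2-[(2S,3R,4R)-3-[(benzyloxy)methyl]-2-methyl-6-oxooxan-4-yl]acetate
Product: 9 methyl 2-[(2S,3R,4S)-3-[(benzyloxy)methyl]-5-(hydroxymethylidene)-2-methyl-6-oxooxan-4-yl]acetate (enol tautomer of the α-formyl lactone, enol geometry not fixed)
Conditions: LiN(iPr)2 (1.1 equiv), THF, −78 °C; HCO2Me, −78 → −20 °C; aq. NH4Cl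
Reagents that add atoms: methyl formate, COC=O
Why: Crossed Claisen formylation in which the lactone α-CH2, several pKa units more acidic than the CH2 of the acyclic methyl ester, should be enolised selectively, so that the formyl carbon (later C6) is attached to the future C5 and the two CH2–C=O arms on the stereocentre stay distinct.

Step 9
Reactants: 9 methyl 2-[(2S,3R,4S)-3-[(benzyloxy)methyl]-5-(hydroxymethylidene)-2-methyl-6-oxooxan-4-yl]acetate
Product: 11 methyl (2S,3R,4S)-3-[(benzyloxy)methyl]-4-(2-methoxy-2-oxoethyl)-2-methyl-3,4-dihydro-2H-pyran-5-carboxylate, via cyclic 6-methoxy acetal 10 (not isolated)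
Conditions: HCl (1.25 M in MeOH), 0 → 50 °C
Reagents that add atoms: methanol, CO
Why: Acid-catalysed methanolysis and recyclisation of an α-formyl δ-lactone, a known entry to 3,4-dihydro-2H-pyran-5-carboxylates, in which the lactone carbonyl becomes the C5 methyl ester, the freed C2 hydroxyl adds to the formyl carbon (6-exo-trig) and the resulting acetal loses methanol to give the vinylogous carbonate as the thermodynamic sink, with C2, C3 and C4 untouched.

Step 10
Reactants: 11 methyl (2S,3R,4S)-3-[(benzyloxy)methyl]-4-(2-methoxy-2-oxoethyl)-2-methyl-3,4-dihydro-2H-pyran-5-carboxylate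
Product: 12 2-[(2S,3R,4S)-3-[(benzyloxy)methyl]-5-(methoxycarbonyl)-2-methyl-3,4-dihydro-2H-pyran-4-yl]acetic acid
Conditions: LiOH·H2O (1.5 equiv), THF/H2O (3:1), 0 °C; then 1 M HCl to pH 3
Reagents that add atoms: lithium hydroxide, [Li+].[OH-]
Why: Chemoselective saponification in which the saturated side-chain ester should be hydrolysed while the C5 ester, deactivated as a vinylogous carbonate by donation from O1, stays intact.

Step 11
Reactants: 12 2-[(2S,3R,4S)-3-[(benzyloxy)methyl]-5-(methoxycarbonyl)-2-methyl-3,4-dihydro-2H-pyran-4-yl]acetic acid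
Product: 13 methyl (2S,3R,4S)-3-[(benzyloxy)methyl]-4-[2-(ethenyloxy)-2-oxoethyl]-2-methyl-3,4-dihydro-2H-pyran-5-carboxylate
Conditions: Pd(OAc)2 (5 mol %), KOH (10 mol %), vinyl acetate (solvent), rt, dark
Reagents that add atoms: vinyl acetate, C=COC(C)=O
Why: Palladium-catalysed transvinylation (vinyl interchange) of a carboxylic acid with vinyl acetate should give the O-vinyl ester under near-neutral conditions that leave the benzyl ether and the enol-ether ester alone.

Step 12
Reactants: 14 benzene-1,2-diol (catechol)
Product: 15 1,2-bis(benzyloxy)benzene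
Conditions: BnBr (2.2 equiv), K2CO3, DMF, 60 °C
Reagents that add atoms: benzyl bromide, BrCc1ccccc1
Why: Double Williamson etherification of the two phenols, which masks the oxidation-prone catechol with groups that leave by hydrogenolysis in the last step.

Step 13
Reactants: 15 1,2-bis(benzyloxy)benzene
Product: 16 1,2-bis(benzyloxy)-4-iodobenzene
Conditions: N-iodosuccinimide (1.0 equiv), CF3CO2H (cat.), MeCN, rt
Reagents that add atoms: N-iodosuccinimide, O=C1CCC(=O)N1I
Why: Electrophilic aromatic iodination, which should go para to an alkoxy group on the activated central ring, whose positions 4 and 5 are equivalent, and not on the unactivated benzyl rings.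

Step 14
Reactants: 13 methyl (2S,3R,4S)-3-[(benzyloxy)methyl]-4-[2-(ethenyloxy)-2-oxoethyl]-2-methyl-3,4-dihydro-2H-pyran-5-carboxylate; 16 1,2-bis(benzyloxy)-4-iodobenzene
Product: 17 methyl (2S,3R,4S)-4-{2-[2-(3,4-bis(benzyloxy)phenyl)ethoxy]-2-oxoethyl}-3-[(benzyloxy)methyl]-2-methyl-3,4-dihydro-2H-pyran-5-carboxylate
Conditions: 16 (3 equiv), 10-phenylphenothiazine (5 mol %), cyclohexanethiol (10 mol %), HCO2Na (5 equiv), DMSO/H2O (19:1), 400–450 nm LEDs, rt
Reagents that add atoms: none
Why: The excited phenothiazine (or the CO2 radical anion formed from formate in the chain) transfers an electron to 16, iodide leaves, and the 3,4-bis(benzyloxy)phenyl σ-radical adds to the terminal CH2 of the O-vinyl group of 13; the α-acyloxyalkyl radical takes a hydrogen atom from the thiol, and the thiyl radical is returned to thiol by formate with release of CO2. The closest known reaction type is the photoredox/thiol anti-Markovnikov hydroarylation of heteroatom-substituted terminal alkenes (enol esters, enamides, vinyl carbamates) with (hetero)aryl halides, a reductive variant of the Meerwein arylation of vinyl acetate. No ring is closed and no stereocentre is formed or touched, since C2, C3 and C4 are remote from both radical centres. The step needs regioselectivity for the terminal carbon, chemoselectivity for the vinyl ester over the ring C5=C6 bond, and addition that outruns simple reduction of the aryl radical. The first should follow from the unsubstituted terminus and the oxygen-stabilised adduct radical, the second from C5=C6 being trisubstituted and push–pull deactivated, and the third from the low thiol loading and the excess of 16. The radical site of 16 lies meta and para to the benzyloxy groups, so no 1,5-hydrogen shift from a benzylic CH2 can compete.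

Step 15
Reactants: 17 methyl (2S,3R,4S)-4-{2-[2-(3,4-bis(benzyloxy)phenyl)ethoxy]-2-oxoethyl}-3-[(benzyloxy)methyl]-2-methyl-3,4-dihydro-2H-pyran-5-carboxylate
Product: 18 methyl (2S,3R,4S)-4-{2-[2-(3,4-dihydroxyphenyl)ethoxy]-2-oxoethyl}-3-(hydroxymethyl)-2-methyl-3,4-dihydro-2H-pyran-5-carboxylate (target)
Conditions: H2 (1 atm), Pd/C (10 wt %), EtOAc/MeOH, rt
Reagents that add atoms: none
Why: Catalytic hydrogenolysis should cleave the two aryl benzyl ethers and the alkyl benzyl ether in one neutral operation, the trisubstituted push–pull C5=C6 bond being reluctant to hydrogenate and the neutral medium avoiding lactonisation of the freed CH2OH onto the neighbouring ester.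

**Compound list**

1 | (2E)-but-2-en-1-ol | C/C=C/CO | starting material
2 | [(2S,3S)-3-methyloxiran-2-yl]methanol | C[C@@H]1O[C@H]1CO | intermediate
3 | (2R,3S)-2-ethenylbutane-1,3-diol | C[C@H](O)[C@@H](CO)C=C | intermediate
4 | (2S,3R)-3-[(benzyloxy)methyl]pent-4-en-2-ol | C[C@H](O)[C@@H](COCc1ccccc1)C=C | intermediate
5 | (2S,3R)-3-[(benzyloxy)methyl]pent-4-en-2-yl prop-2-enoate | C[C@H](OC(=O)C=C)[C@@H](COCc1ccccc1)C=C | intermediate
6 | (5R,6S)-5-[(benzyloxy)methyl]-6-methyl-5,6-dihydro-2H-pyran-2-one | C[C@@H]1OC(=O)C=C[C@@H]1COCc1ccccc1 | intermediate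
7 | dimethyl 2-[(2S,3R,4R)-3-[(benzyloxy)methyl]-2-methyl-6-oxooxan-4-yl]propanedioate | C[C@@H]1OC(=O)C[C@@H](C(C(=O)OC)C(=O)OC)[C@@H]1COCc1ccccc1 | intermediate
8 | methyl 2-[(2S,3R,4R)-3-[(benzyloxy)methyl]-2-methyl-6-oxooxan-4-yl]acetate | C[C@@H]1OC(=O)C[C@@H](CC(=O)OC)[C@@H]1COCc1ccccc1 | intermediate
9 | methyl 2-[(2S,3R,4S)-3-[(benzyloxy)methyl]-5-(hydroxymethylidene)-2-methyl-6-oxooxan-4-yl]acetate (enol geometry not fixed) | C[C@@H]1OC(=O)C(=CO)[C@@H](CC(=O)OC)[C@@H]1COCc1ccccc1 | intermediate
10 | methyl (2S,3R,4S)-3-[(benzyloxy)methyl]-6-methoxy-4-(2-methoxy-2-oxoethyl)-2-methyloxane-5-carboxylate (target numbering, mixture of C5/C6 epimers, not isolated) | COC(=O)C1C(OC)O[C@@H](C)[C@@H](COCc2ccccc2)[C@@H]1CC(=O)OC | intermediate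
11 | methyl (2S,3R,4S)-3-[(benzyloxy)methyl]-4-(2-methoxy-2-oxoethyl)-2-methyl-3,4-dihydro-2H-pyran-5-carboxylate | COC(=O)C1=CO[C@@H](C)[C@@H](COCc2ccccc2)[C@@H]1CC(=O)OC | intermediate
12 | 2-[(2S,3R,4S)-3-[(benzyloxy)methyl]-5-(methoxycarbonyl)-2-methyl-3,4-dihydro-2H-pyran-4-yl]acetic acid | COC(=O)C1=CO[C@@H](C)[C@@H](COCc2ccccc2)[C@@H]1CC(=O)O | intermediate
13 | methyl (2S,3R,4S)-3-[(benzyloxy)methyl]-4-[2-(ethenyloxy)-2-oxoethyl]-2-methyl-3,4-dihydro-2H-pyran-5-carboxylate | COC(=O)C1=CO[C@@H](C)[C@@H](COCc2ccccc2)[C@@H]1CC(=O)OC=C | intermediate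
14 | benzene-1,2-diol (catechol) | Oc1ccccc1O | starting material
15 | 1,2-bis(benzyloxy)benzene | c1ccc(COc2ccccc2OCc2ccccc2)cc1 | intermediate
16 | 1,2-bis(benzyloxy)-4-iodobenzene | Ic1ccc(OCc2ccccc2)c(OCc2ccccc2)c1 | intermediate
17 | methyl (2S,3R,4S)-4-{2-[2-(3,4-bis(benzyloxy)phenyl)ethoxy]-2-oxoethyl}-3-[(benzyloxy)methyl]-2-methyl-3,4-dihydro-2H-pyran-5-carboxylate | COC(=O)C1=CO[C@@H](C)[C@@H](COCc2ccccc2)[C@@H]1CC(=O)OCCc1ccc(OCc2ccccc2)c(OCc2ccccc2)c1 | intermediate
18 | methyl (2S,3R,4S)-4-{2-[2-(3,4-dihydroxyphenyl)ethoxy]-2-oxoethyl}-3-(hydroxymethyl)-2-methyl-3,4-dihydro-2H-pyran-5-carboxylate | COC(=O)C1=CO[C@@H](C)[C@@H](CO)[C@@H]1CC(=O)OCCc1ccc(O)c(O)c1 | target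

**Step count and risks**

Total step count: 15. Longest linear sequence: 13 steps (steps 1–11, 14, 15); steps 12–13 form the aryl branch.

Steps most likely to fail:

Step 14. The aryl radical may be reduced to the arene or may add to the ring C5=C6 bond before it meets the vinyl group, and the vinyl ester may be lost by acyl transfer in the aqueous formate medium. The fallback sets out from acid 12. Esterification with 2-bromoethanol (EDC·HCl, DMAP, CH2Cl2, 0 °C → rt) should give methyl (2S,3R,4S)-3-[(benzyloxy)methyl]-4-[2-(2-bromoethoxy)-2-oxoethyl]-2-methyl-3,4-dihydro-2H-pyran-5-carboxylate F1. Nickel-catalysed reductive cross-electrophile coupling of this alkyl bromide with aryl iodide 16 (NiI2, 4,4'-di-tert-butyl-2,2'-bipyridine, NaI, Zn, DMPU, 60 °C) then forms the same CH2–aryl bond and comes back to the route at 17.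

Step 8. Enolisation of the side-chain ester may compete with enolisation of the lactone, which after step 9 would show up as loss of configuration at C4, and methoxide set free may open the lactone. The fallback sets out from lactone 8. Heating with tert-butoxybis(dimethylamino)methane (Bredereck's reagent) in toluene at 90 °C, with no strong base, should condense at the more activated lactone methylene to give methyl 2-[(2S,3R,4S,5E)-3-[(benzyloxy)methyl]-5-[(dimethylamino)methylidene]-2-methyl-6-oxooxan-4-yl]acetate F2. Treatment of this enaminone with HCl in MeOH as in step 9 should pass through 10 and come back to the route at 11.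

Step 15. Cleavage of the aliphatic benzyl ether may be slow, so that saturation of the C5=C6 bond competes or the hydrogenolysis stops short. The fallback sets out from 17 and uses non-reductive Lewis-acid debenzylation (BCl3, pentamethylbenzene as benzyl-cation scavenger, CH2Cl2, −78 °C, methanol quench), which should give 18 directly; it makes no new compound (F0).

**Further compounds**

F1 | step 14 | methyl (2S,3R,4S)-3-[(benzyloxy)methyl]-4-[2-(2-bromoethoxy)-2-oxoethyl]-2-methyl-3,4-dihydro-2H-pyran-5-carboxylate | COC(=O)C1=CO[C@@H](C)[C@@H](COCc2ccccc2)[C@@H]1CC(=O)OCCBr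
F2 | step 8 | methyl 2-[(2S,3R,4S,5E)-3-[(benzyloxy)methyl]-5-[(dimethylamino)methylidene]-2-methyl-6-oxooxan-4-yl]acetate | C[C@@H]1OC(=O)/C(=C/N(C)C)[C@@H](CC(=O)OC)[C@@H]1COCc1ccccc1
F0 | step 15 | none | none
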